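The spiro γ-lactone is disconnected at the O–C9 bond. Its ring oxygen sits on C9, allylic to the E C10=C11 alkene, which is exactly what selenolactonisation of a C9=C10 alkene by the C8 acid followed by selenoxide elimination toward C11 leaves behind. In one operation the key step closes the five-membered lactone ring on the quaternary C6 of the cyclohexenone ring, forms the O–C9 and C10–Se bonds and sets C9 and C10. Its precursor is the C6-quaternary cyclohexenone acetic acid bearing an E C9=C10 alkenyl chain with the citronellal methine at C11, a silyl ether at C4 and a second silyl ether on the C15 carbinol.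

Key step: step 8

Numbering used throughout (target atoms): C1 ring ketone, C2=C3 ring alkene, C4 oxygenated ring carbon, C5 ring CH2, C6 spiro/quaternary carbon, C7 CH2 and C8 carbonyl of the acid arm, C9 lactone O–CH, C10–C15 side chain (methyl on C11, carbinol C15).

Assumption: ketone 5 responds to the chiral amide in the sense generally accepted for 4-substituted cyclohexanones, the (S,S)-amide delivering the (4R)-enolate 6. Should the sense be opposite, the (R,R)-amine salt is used in step 3 and nothing else changes.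

Remarks on the design:
- **Stereochemical consistency.** Anti addition to the E C9=C10 alkene gives the (10R,11R) selenide 18, and syn elimination from that pair can only give the E C10=C11 alkene. Acid 17 and selenide 18 as drawn are therefore consistent with each other and with the target.
- **Descriptor changes without inversion.** C4 is R up to 14 and S from 15 on, and C9 is S in 18 and 19 and R from 20 on, only because CIP priorities change.
- **C15 hydroxyl.** It is carried as a triethylsilyl ether from step 2 to step 10, so that it stays out of the enolate, sulfonylation and selenium chemistry. It is removed together with the C4 silyl group.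
- **Ester cleavage.** The methyl ester is cleaved without hydroxide, to protect the γ-silyloxy enone.
- **Enantiomeric purity.** Antipodal ring material surviving step 3 would be carried by the same relay into the Z C10=C11 diastereomer, which chromatography should remove, so the purity of the target does not rest on step 3 alone.

Step 1
Reactants: 1 (R)-citronellal
Product: 3 (3R,5E)-7-hydroxy-3,7-dimethyloct-5-enal, via allylic hydroperoxide 2 (not isolated)
Conditions: O2, tetraphenylporphyrin (catalytic), visible light, CH2Cl2, 0 °C; then PPh3, 0 °C → rt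
Reagents that add atoms: dioxygen O=O
Why: Schenck ene reaction: singlet oxygen takes an allylic hydrogen from the C5 methylene of citronellal with migration of the double bond, which should give the E-configured tertiary hydroperoxide (beside the secondary regioisomer, which should be separable) that PPh3 reduces to the alcohol, while the C3 stereocentre of citronellal is not touched.

Step 2
Reactants: 3 (3R,5E)-7-hydroxy-3,7-dimethyloct-5-enal
Product: 4 (3R,5E)-3,7-dimethyl-7-(triethylsilyloxy)oct-5-enal
Conditions: Et3SiOTf, 2,6-lutidine, CH2Cl2, −78 °C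
Reagents that add atoms: triethylsilyl trifluoromethanesulfonate CC[Si](CC)(CC)OS(=O)(=O)C(F)(F)F
Why: Silyl triflate silylation of a tertiary alcohol with a hindered pyridine base is routine at −78 °C and should leave the aldehyde unenolised, and the cap keeps the carbinol out of the enolate, sulfonylation and selenium steps that follow.

Step 3
Reactants: 5 4-(tert-butyldimethylsilyloxy)cyclohexanone; 4 (3R,5E)-3,7-dimethyl-7-(triethylsilyloxy)oct-5-enal
Product: 7 (4R)-4-(tert-butyldimethylsilyloxy)-2-[(3R,5E)-1-hydroxy-3,7-dimethyl-7-(triethylsilyloxy)oct-5-en-1-yl]cyclohexan-1-one (C2/C1' epimer mixture), via lithium enolate 6 (not isolated)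
Conditions: (S,S)-bis(1-phenylethyl)amine·HCl (1.05 equiv), n-BuLi (2.1 equiv), THF, −78 → 0 °C; then 5, −78 °C; then 4 (1.2 equiv), −78 °C; aqueous NH4Cl
Reagents that add atoms: none
Why: Enantioselective deprotonation with the twofold-symmetric chiral lithium amide in the presence of LiCl (Simpkins–Koga desymmetrisation) should remove one of the two enantiotopic α-hydrogens and so fix C4 as R in the enolate, which is trapped directly by the aldehyde in a lithium aldol addition at −78 °C before it can equilibrate, and the two new centres need no control because both become trigonal in step 4.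

Step 4
Reactants: 7 (4R)-4-(tert-butyldimethylsilyloxy)-2-[(3R,5E)-1-hydroxy-3,7-dimethyl-7-(triethylsilyloxy)oct-5-en-1-yl]cyclohexan-1-one
Product: 9 (2E,4R)-4-(tert-butyldimethylsilyloxy)-2-[(3R,5E)-3,7-dimethyl-7-(triethylsilyloxy)oct-5-en-1-ylidene]cyclohexan-1-one, via mesylate 8 (not isolated)
Conditions: MeSO2Cl, Et3N, CH2Cl2, 0 °C; then DBU, 0 °C → rt
Reagents that add atoms: none
Why: Sulfonylation of the aldol hydroxyl and base-induced E1cB elimination through the ketone enolate should give the conjugated exocyclic enone, mainly as the more stable E isomer, and either geometry would feed the same dienolate in step 5.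

Step 5
Reactants: 9 (2E,4R)-4-(tert-butyldimethylsilyloxy)-2-[(3R,5E)-3,7-dimethyl-7-(triethylsilyloxy)oct-5-en-1-ylidene]cyclohexan-1-one; 10 methyl bromoacetate
Product: 12 methyl 2-[(1R,5R)-5-(tert-butyldimethylsilyloxy)-1-[(1E,3R,5E)-3,7-dimethyl-7-(triethylsilyloxy)octa-1,5-dien-1-yl]-2-oxocyclohexyl]acetate, via potassium dienolate 11 (not isolated)
Conditions: KN(SiMe3)2 (0.95 equiv), THF, −78 → 0 °C; then 10, −78 °C
Reagents that add atoms: none
Why: Deconjugative α-alkylation of a thermodynamic dienolate: proton exchange through the slight excess of ketone and the liberated amine at 0 °C should favour the through-conjugated potassium dienolate formed by loss of a C10 hydrogen, which reacts with the bromoester at its α-carbon C6 to leave the E C9=C10 alkene, and the electrophile should enter axially on the half-chair that keeps the C4 silyloxy group equatorial, hence trans to that group, which sets C6 as R.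

Step 6
Reactants: 12 methyl 2-[(1R,5R)-5-(tert-butyldimethylsilyloxy)-1-[(1E,3R,5E)-3,7-dimethyl-7-(triethylsilyloxy)octa-1,5-dien-1-yl]-2-oxocyclohexyl]acetate
Product: 15 methyl 2-[(1R,5S)-5-(tert-butyldimethylsilyloxy)-1-[(1E,3R,5E)-3,7-dimethyl-7-(triethylsilyloxy)octa-1,5-dien-1-yl]-2-oxocyclohex-3-en-1-yl]acetate, via lithium enolate 13 (not isolated), via enol silane 14 (not isolated)
Conditions: LiN(SiMe3)2, THF, −78 °C; Me3SiCl; then Pd(OAc)2, MeCN, rt
Reagents that add atoms: none
Why: Saegusa–Ito dehydrogenation: C2 is the only enolisable ketone position and the ketone is deprotonated ahead of the ester, so a single enol silane should form, and Pd(OAc)2 (divalent palladium) turns it by way of an oxa-π-allyl complex and loss of a C3 hydrogen into the enone, as is well established for 4-silyloxycyclohexanones.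

Step 7
Reactants: 15 methyl 2-[(1R,5S)-5-(tert-butyldimethylsilyloxy)-1-[(1E,3R,5E)-3,7-dimethyl-7-(triethylsilyloxy)octa-1,5-dien-1-yl]-2-oxocyclohex-3-en-1-yl]acetate
Product: 17 2-[(1R,5S)-5-(tert-butyldimethylsilyloxy)-1-[(1E,3R,5E)-3,7-dimethyl-7-(triethylsilyloxy)octa-1,5-dien-1-yl]-2-oxocyclohex-3-en-1-yl]acetic acid, via trimethylstannyl ester 16 (not isolated)
Conditions: Me3SnOH, ClCH2CH2Cl, 70 °C; brief cold 0.1 M HCl wash
Reagents that add atoms: trimethyltin hydroxide C[Sn](C)(C)O
Why: Me3SnOH cleaves unhindered methyl esters under neutral conditions through the stannyl ester, which avoids hydroxide and so should spare the γ-silyloxy enone from conjugate addition and from enolisation at C4.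

Step 8
Reactants: 17 2-[(1R,5S)-5-(tert-butyldimethylsilyloxy)-1-[(1E,3R,5E)-3,7-dimethyl-7-(triethylsilyloxy)octa-1,5-dien-1-yl]-2-oxocyclohex-3-en-1-yl]acetic acid
Product: 18 (1S,5R,9S)-9-(tert-butyldimethylsilyloxy)-1-[(1R,2R,4E)-2,6-dimethyl-1-(phenylselanyl)-6-(triethylsilyloxy)hept-4-en-1-yl]-2-oxaspiro[4.5]dec-7-ene-3,6-dione
Conditions: Et3N, CH2Cl2, −78 °C; then PhSeCl, −78 → 0 °C
Reagents that add atoms: phenylselenenyl chloride Cl[Se]c1ccccc1
Why: PhSeCl adds reversibly to the E C9=C10 alkene to give a seleniranium ion, which the C8 carboxylate (present as its triethylammonium salt) opens anti at C9; the closest known reaction type is the phenylselenolactonisation of γ,δ-unsaturated acids. The lactone ring closes in the 5-exo-trig mode through the new O–C9 bond, which is geometrically preferred over 6-endo attack at C10 and turns C6 into the spiro atom. C10 is controlled by the alkene geometry, since anti addition across the E alkene ties it to C9 and gives (10R) next to the untouched (11R) centre. C9 is controlled by the quaternary C6: with the C7 arm placed for backside attack, the rotamer about C6–C9 that puts the selenium-bearing C10 beside the flat C1 carbonyl and not beside the C5 methylene is the less crowded one, so C10 should end cis to C1 on the lactone ring. The step needs chemoselectivity for C9=C10, which the substrate provides because the enone is too electron-poor for PhSeCl and the C13=C14 alkene has no internal nucleophile within reach, so that any adduct formed there reverts and the material drains into the lactone. It also needs the acid to be the only nucleophile, which is why the C4 oxygen, cis to the alkenyl arm, and the C15 oxygen both stay silylated.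

Step 9
Reactants: 18 (1S,5R,9S)-9-(tert-butyldimethylsilyloxy)-1-[(1R,2R,4E)-2,6-dimethyl-1-(phenylselanyl)-6-(triethylsilyloxy)hept-4-en-1-yl]-2-oxaspiro[4.5]dec-7-ene-3,6-dione
Product: 20 (1R,5R,9S)-9-(tert-butyldimethylsilyloxy)-1-[(1E,4E)-2,6-dimethyl-6-(triethylsilyloxy)hepta-1,4-dien-1-yl]-2-oxaspiro[4.5]dec-7-ene-3,6-dione, via selenoxide 19 (not isolated)
Conditions: mCPBA (1.05 equiv), CH2Cl2, −78 °C; then Et3N, −78 °C → rt
Reagents that add atoms: none
Why: Chemoselective oxidation of selenium at −78 °C followed by selenoxide syn-elimination: the hydrogen on the oxygen-bearing C9 is avoided, so the single C11 hydrogen is taken through the five-membered cyclic transition state, and with the (10R,11R) configuration this eclipses C9 with the C11 methyl, which should give the E C10=C11 alkene.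

Step 10
Reactants: 20 (1R,5R,9S)-9-(tert-butyldimethylsilyloxy)-1-[(1E,4E)-2,6-dimethyl-6-(triethylsilyloxy)hepta-1,4-dien-1-yl]-2-oxaspiro[4.5]dec-7-ene-3,6-dione
Product: 21 (1R,5R,9S)-9-hydroxy-1-[(1E,4E)-6-hydroxy-2,6-dimethylhepta-1,4-dien-1-yl]-2-oxaspiro[4.5]dec-7-ene-3,6-dione
Conditions: HF·pyridine, pyridine, THF, 0 °C → rt
Reagents that add atoms: none
Why: Fluoride-mediated desilylation with pyridine-buffered HF·pyridine should remove the tertiary triethylsilyl and the secondary tert-butyldimethylsilyl group in one operation, without the basicity that γ-hydroxy enones tolerate poorly and without enough acidity to ionise the tertiary allylic alcohol or the allylic lactone.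

Step 11
Reactants: 21 (1R,5R,9S)-9-hydroxy-1-[(1E,4E)-6-hydroxy-2,6-dimethylhepta-1,4-dien-1-yl]-2-oxaspiro[4.5]dec-7-ene-3,6-dione
Product: 22 [(1R,5R,9S)-1-[(1E,4E)-6-hydroxy-2,6-dimethylhepta-1,4-dien-1-yl]-3,6-dioxo-2-oxaspiro[4.5]dec-7-en-9-yl] acetate (the target)
Conditions: Ac2O, pyridine, CH2Cl2, 0 °C → rt
Reagents that add atoms: acetic anhydride CC(=O)OC(C)=O
Why: Acetylation with Ac2O in pyridine should be selective for the secondary allylic C4 hydroxyl, since the tertiary C15 carbinol is not acylated without a nucleophilic catalyst, and C4 keeps its configuration because its C–O bond is not broken.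

Compound list
1 | (R)-citronellal, (3R)-3,7-dimethyloct-6-enal | O=CC[C@H](C)CCC=C(C)C | starting material
2 | (3R,5E)-7-hydroperoxy-3,7-dimethyloct-5-enal | O=CC[C@H](C)C/C=C/C(C)(C)OO | intermediate (not isolated)
3 | (3R,5E)-7-hydroxy-3,7-dimethyloct-5-enal | O=CC[C@H](C)C/C=C/C(C)(C)O | intermediate
4 | (3R,5E)-3,7-dimethyl-7-(triethylsilyloxy)oct-5-enal | O=CC[C@H](C)C/C=C/C(C)(C)O[Si](CC)(CC)CC | intermediate
5 | 4-(tert-butyldimethylsilyloxy)cyclohexanone | O=C1CCC(O[Si](C)(C)C(C)(C)C)CC1 | starting material
6 | lithium (4R)-4-(tert-butyldimethylsilyloxy)cyclohex-1-en-1-olate | [Li]OC1=CC[C@H](O[Si](C)(C)C(C)(C)C)CC1 | intermediate (not isolated)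
7 | (4R)-4-(tert-butyldimethylsilyloxy)-2-[(3R,5E)-1-hydroxy-3,7-dimethyl-7-(triethylsilyloxy)oct-5-en-1-yl]cyclohexan-1-one, epimer mixture at C2 and C1' | O=C1CC[C@@H](O[Si](C)(C)C(C)(C)C)CC1C(O)C[C@H](C)C/C=C/C(C)(C)O[Si](CC)(CC)CC | intermediate
8 | C1' methanesulfonate of 7 | O=C1CC[C@@H](O[Si](C)(C)C(C)(C)C)CC1C(OS(C)(=O)=O)C[C@H](C)C/C=C/C(C)(C)O[Si](CC)(CC)CC | intermediate (not isolated)
9 | (2E,4R)-4-(tert-butyldimethylsilyloxy)-2-[(3R,5E)-3,7-dimethyl-7-(triethylsilyloxy)oct-5-en-1-ylidene]cyclohexan-1-one | O=C1CC[C@@H](O[Si](C)(C)C(C)(C)C)C/C1=C\C[C@H](C)C/C=C/C(C)(C)O[Si](CC)(CC)CC | intermediate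
10 | methyl bromoacetate | BrCC(=O)OC | starting material
11 | potassium (4R)-4-(tert-butyldimethylsilyloxy)-2-[(1E,3R,5E)-3,7-dimethyl-7-(triethylsilyloxy)octa-1,5-dien-1-yl]cyclohex-1-en-1-olate | [K]OC1=C(/C=C/[C@H](C)C/C=C/C(C)(C)O[Si](CC)(CC)CC)C[C@H](O[Si](C)(C)C(C)(C)C)CC1 | intermediate (not isolated)
12 | methyl 2-[(1R,5R)-5-(tert-butyldimethylsilyloxy)-1-[(1E,3R,5E)-3,7-dimethyl-7-(triethylsilyloxy)octa-1,5-dien-1-yl]-2-oxocyclohexyl]acetate | COC(=O)C[C@@]1(/C=C/[C@H](C)C/C=C/C(C)(C)O[Si](CC)(CC)CC)C[C@H](O[Si](C)(C)C(C)(C)C)CCC1=O | intermediate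
13 | lithium C1=C2 enolate of 12 | COC(=O)C[C@@]1(/C=C/[C@H](C)C/C=C/C(C)(C)O[Si](CC)(CC)CC)C[C@H](O[Si](C)(C)C(C)(C)C)CC=C1O[Li] | intermediate (not isolated)
14 | methyl 2-[(1R,5R)-5-(tert-butyldimethylsilyloxy)-1-[(1E,3R,5E)-3,7-dimethyl-7-(triethylsilyloxy)octa-1,5-dien-1-yl]-2-(trimethylsilyloxy)cyclohex-2-en-1-yl]acetate | COC(=O)C[C@@]1(/C=C/[C@H](C)C/C=C/C(C)(C)O[Si](CC)(CC)CC)C[C@H](O[Si](C)(C)C(C)(C)C)CC=C1O[Si](C)(C)C | intermediate (not isolated)
15 | methyl 2-[(1R,5S)-5-(tert-butyldimethylsilyloxy)-1-[(1E,3R,5E)-3,7-dimethyl-7-(triethylsilyloxy)octa-1,5-dien-1-yl]-2-oxocyclohex-3-en-1-yl]acetate | COC(=O)C[C@@]1(/C=C/[C@H](C)C/C=C/C(C)(C)O[Si](CC)(CC)CC)C[C@H](O[Si](C)(C)C(C)(C)C)C=CC1=O | intermediate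
16 | trimethylstannyl ester of 17 | C[Sn](C)(C)OC(=O)C[C@@]1(/C=C/[C@H](C)C/C=C/C(C)(C)O[Si](CC)(CC)CC)C[C@H](O[Si](C)(C)C(C)(C)C)C=CC1=O | intermediate (not isolated)
17 | 2-[(1R,5S)-5-(tert-butyldimethylsilyloxy)-1-[(1E,3R,5E)-3,7-dimethyl-7-(triethylsilyloxy)octa-1,5-dien-1-yl]-2-oxocyclohex-3-en-1-yl]acetic acid | OC(=O)C[C@@]1(/C=C/[C@H](C)C/C=C/C(C)(C)O[Si](CC)(CC)CC)C[C@H](O[Si](C)(C)C(C)(C)C)C=CC1=O | intermediate (precursor of the key step)
18 | (1S,5R,9S)-9-(tert-butyldimethylsilyloxy)-1-[(1R,2R,4E)-2,6-dimethyl-1-(phenylselanyl)-6-(triethylsilyloxy)hept-4-en-1-yl]-2-oxaspiro[4.5]dec-7-ene-3,6-dione | CC(C)(C)[Si](C)(C)O[C@@H]1C=CC(=O)[C@@]2(CC(=O)O[C@@H]2[C@H]([Se]c3ccccc3)[C@H](C)C/C=C/C(C)(C)O[Si](CC)(CC)CC)C1 | intermediate (product of the key step)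
19 | selenoxide of 18 (mixture at selenium) | CC(C)(C)[Si](C)(C)O[C@@H]1C=CC(=O)[C@@]2(CC(=O)O[C@@H]2[C@H]([Se](=O)c3ccccc3)[C@H](C)C/C=C/C(C)(C)O[Si](CC)(CC)CC)C1 | intermediate (not isolated)
20 | (1R,5R,9S)-9-(tert-butyldimethylsilyloxy)-1-[(1E,4E)-2,6-dimethyl-6-(triethylsilyloxy)hepta-1,4-dien-1-yl]-2-oxaspiro[4.5]dec-7-ene-3,6-dione | CC(C)(C)[Si](C)(C)O[C@@H]1C=CC(=O)[C@@]2(CC(=O)O[C@@H]2/C=C(\C)C/C=C/C(C)(C)O[Si](CC)(CC)CC)C1 | intermediate
21 | (1R,5R,9S)-9-hydroxy-1-[(1E,4E)-6-hydroxy-2,6-dimethylhepta-1,4-dien-1-yl]-2-oxaspiro[4.5]dec-7-ene-3,6-dione | O[C@@H]1C=CC(=O)[C@@]2(CC(=O)O[C@@H]2/C=C(\C)C/C=C/C(C)(C)O)C1 | intermediate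
22 | [(1R,5R,9S)-1-[(1E,4E)-6-hydroxy-2,6-dimethylhepta-1,4-dien-1-yl]-3,6-dioxo-2-oxaspiro[4.5]dec-7-en-9-yl] acetate | CC(=O)O[C@@H]1C=CC(=O)[C@@]2(CC(=O)O[C@@H]2/C=C(\C)C/C=C/C(C)(C)O)C1 | target

Total step count: 11. Longest linear sequence: 11 steps (steps 1–11 from citronellal 1); ketone 5 is commercial and enters at step 3.

Steps most likely to fail

1. Step 8 (key step). What may go wrong: low facial discrimination in the ring closure, so that both C9 epimers (each with its anti-related C10) form, or competing 6-endo closure at C10. Fallback: reagent control in place of substrate control. Setting out from acid 17, the selenium electrophile is replaced by an enantiopure arylselenenyl triflate. It is made from bis[2-[(1S)-1-hydroxyethyl]phenyl] diselenide with Br2 and AgOSO2CF3 at −78 °C and used with 2,6-di-tert-butylpyridine. Both antipodes of the diselenide are accessible, and the one matched to the substrate is kept. Asymmetric selenolactonisation with such reagents is established and should give the aryl selenide lactone F1. Oxidation with mCPBA at −78 °C gives the selenoxide F2, which eliminates on warming toward C11 and rejoins the route at diene lactone 20.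

2. Step 5. What may go wrong: enolisation at C2 in place of C10 so that the bromoester ends up at C2, attack through oxygen or through C10 of the dienolate, or entry of the electrophile cis to the C4 silyloxy group. Fallback: regiospecific enolate generation from an isolated enol silane. Setting out from enone 9, silylation under equilibrating conditions (Me3SiCl, NaI, Et3N, MeCN, rt) should give the through-conjugated silyl dienol ether F3. It can be purified and its constitution confirmed before it is committed. MeLi in THF then releases the amine-free lithium dienolate F4, and alkylation with 10 (DMPU as co-solvent, −78 °C) returns to keto ester 12.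

3. Step 3. What may go wrong: erosion of enantioselectivity when the chiral enolate is quenched externally by the aldehyde, and proton transfer between residual amide or amine and the enolisable aldehyde, leading to self-condensation of 4 or a stalled aldol. Fallback: internal-quench silylation followed by an amine-free aldol. Setting out from ketone 5, deprotonation by the same chiral lithium amide with Me3SiCl already present at −78 °C traps the enolate at once as (4R)-4-(tert-butyldimethylsilyloxy)-1-(trimethylsilyloxy)cyclohex-1-ene F5. This can be purified and its enantiomeric purity measured. MeLi in THF at 0 °C then regenerates lithium enolate 6 free of amine, and addition of 4 at −78 °C gives aldol 7, where the route is rejoined.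

Further compounds
F1 | step 8 | (1S,5R,9S)-9-(tert-butyldimethylsilyloxy)-1-[(1R,2R,4E)-1-[[2-[(1S)-1-hydroxyethyl]phenyl]selanyl]-2,6-dimethyl-6-(triethylsilyloxy)hept-4-en-1-yl]-2-oxaspiro[4.5]dec-7-ene-3,6-dione | CC(C)(C)[Si](C)(C)O[C@@H]1C=CC(=O)[C@@]2(CC(=O)O[C@@H]2[C@H]([Se]c3ccccc3[C@H](C)O)[C@H](C)C/C=C/C(C)(C)O[Si](CC)(CC)CC)C1
F2 | step 8 | selenoxide of F1 (mixture at selenium) | CC(C)(C)[Si](C)(C)O[C@@H]1C=CC(=O)[C@@]2(CC(=O)O[C@@H]2[C@H]([Se](=O)c3ccccc3[C@H](C)O)[C@H](C)C/C=C/C(C)(C)O[Si](CC)(CC)CC)C1
F3 | step 5 | (4R)-4-(tert-butyldimethylsilyloxy)-2-[(1E,3R,5E)-3,7-dimethyl-7-(triethylsilyloxy)octa-1,5-dien-1-yl]-1-(trimethylsilyloxy)cyclohex-1-ene | C[Si](C)(C)OC1=C(/C=C/[C@H](C)C/C=C/C(C)(C)O[Si](CC)(CC)CC)C[C@H](O[Si](C)(C)C(C)(C)C)CC1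
F4 | step 5 | lithium (4R)-4-(tert-butyldimethylsilyloxy)-2-[(1E,3R,5E)-3,7-dimethyl-7-(triethylsilyloxy)octa-1,5-dien-1-yl]cyclohex-1-en-1-olate | [Li]OC1=C(/C=C/[C@H](C)C/C=C/C(C)(C)O[Si](CC)(CC)CC)C[C@H](O[Si](C)(C)C(C)(C)C)CC1
F5 | step 3 | (4R)-4-(tert-butyldimethylsilyloxy)-1-(trimethylsilyloxy)cyclohex-1-ene | C[Si](C)(C)OC1=CC[C@H](O[Si](C)(C)C(C)(C)C)CC1
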